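**Retrosynthetic overview** (C-locants are the chromene locants of the target)
1. Target acid ⇐ hydrolysis of an enol δ-lactone ⇐ lactol from a catalyst-controlled Michael addition of the bicyclic vinylogous acid (C6–H) to cinnamaldehyde (sets the benzylic S centre).
2. Bicyclic core ⇐ Dieckmann closure (C6–C7) of a 5-acetyl-2,3-dihydro-4H-pyran-4-one that carries the quaternary ester at C6 of the pyranone.
3. Pyranone ⇐ acid cyclodehydration of a δ-hydroxy-1,3-diketone, assembled by the key intermolecular aldol (C4–C4a) between a quaternary β-keto ester fragment and an Evans syn-aldol-derived aldehyde (gives cis-2,3-dimethyl and fixes the ring oxygen on C8a).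
4. Quaternary C8 ⇐ Fráter–Seebach prenylation of a (3R)-β-hydroxy ester made from lavandulylated acetoacetate; (R)-lavandulyl iodide ⇐ Evans deconjugative prenylation.
5. Ring order: ring B (dihydropyranone) first, then ring A (carbocycle).

Assumption: stereocentres that are destroyed later (C2 of 12 and 13, the silyloxy/hydroxy-ethyl carbon of 19, 20 and 27–32, the two aldol carbons of 28, the central diketone carbon of 29 and 30, the anomeric carbon of 38) are carried as mixtures and left undefined in the SMILES; 38 and 39 are drawn closed on the C5 oxygen (an O7-closed isomer would converge in step 23).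

**Step 1**
Reactants: 1 (R)-4-benzyloxazolidin-2-one; 2 3-methylbut-2-enoyl chloride
Product: 4 (R)-4-benzyl-3-(3-methylbut-2-enoyl)oxazolidin-2-one, via lithium oxazolidinide 3 (not isolated)
Conditions: n-BuLi, THF, −78 °C; then 2, −78 → 0 °C
Reagents that add atoms: none
Why: N-acylation of the lithiated auxiliary (nucleophilic acyl substitution) at low temperature gives the conjugated imide without vinylketene formation; no stereocentre is formed.

**Step 2**
Reactants: 4 (R)-4-benzyl-3-(3-methylbut-2-enoyl)oxazolidin-2-one; 5 1-bromo-3-methylbut-2-ene (prenyl bromide)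
Product: 7 (R)-4-benzyl-3-[(2R)-5-methyl-2-(prop-1-en-2-yl)hex-4-enoyl]oxazolidin-2-one, via sodium dienolate 6 (not isolated)
Conditions: NaN(SiMe3)2, THF, −78 °C; then 5, −78 → −40 °C
Reagents that add atoms: none
Why: Deconjugative Evans alkylation: γ-deprotonation gives the chelated Z-dienolate, which is prenylated at the α-carbon on the face opposite the benzyl group, setting the (2R) centre and moving the alkene into the isopropenyl position.

**Step 3**
Reactants: 7 (R)-4-benzyl-3-[(2R)-5-methyl-2-(prop-1-en-2-yl)hex-4-enoyl]oxazolidin-2-one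
Product: 8 (2R)-5-methyl-2-(prop-1-en-2-yl)hex-4-en-1-ol [(R)-lavandulol]
Conditions: LiBH4, H2O (1 equiv), Et2O, 0 °C
Reagents that add atoms: none
Why: Reductive cleavage of the imide with borohydride gives the primary alcohol without touching the alkenes or the α-centre and returns the auxiliary.

**Step 4**
Reactants: 8 (2R)-5-methyl-2-(prop-1-en-2-yl)hex-4-en-1-ol
Product: 9 (3R)-3-(iodomethyl)-2,6-dimethylhepta-1,5-diene [(R)-lavandulyl iodide]
Conditions: PPh3, imidazole, iodine, CH2Cl2, 0 °C → rt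
Reagents that add atoms: iodine, [I][I]
Why: Appel-type iodination is an SN2 displacement at the primary carbon, so the adjacent stereocentre is untouched.

**Step 5**
Reactants: 10 ethyl 3-oxobutanoate (ethyl acetoacetate); 9 (3R)-3-(iodomethyl)-2,6-dimethylhepta-1,5-diene
Product: 12 ethyl (4S)-2-acetyl-7-methyl-4-(prop-1-en-2-yl)oct-6-enoate (mixture of C2 epimers), via sodium enolate 11 (not isolated)
Conditions: NaH, THF/DMF 1:1, 0 °C (10 in 1.5-fold excess); then 9, 60 °C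
Reagents that add atoms: none
Why: Acetoacetate alkylation (SN2) with a soft, weakly basic enolate tolerates the β-branched iodide where a stronger base would eliminate; C2 is left as a mixture because step 7 erases it.

**Step 6**
Reactants: 12 ethyl (4S)-2-acetyl-7-methyl-4-(prop-1-en-2-yl)oct-6-enoate
Product: 13 ethyl (4S)-2-[(1R)-1-hydroxyethyl]-7-methyl-4-(prop-1-en-2-yl)oct-6-enoate (mixture of C2 epimers)
Conditions: H2 (4 atm), RuCl2[(R)-BINAP] (1 mol %), EtOH, 50 °C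
Reagents that add atoms: none
Why: Noyori asymmetric hydrogenation of the β-keto ester: the (R)-BINAP catalyst reduces the chelated ketone from one face to give the (R)-carbinol in both C2 epimers, and unfunctionalised alkenes are not reduced at low pressure.

**Step 7**
Reactants: 13 ethyl (4S)-2-[(1R)-1-hydroxyethyl]-7-methyl-4-(prop-1-en-2-yl)oct-6-enoate; 5 1-bromo-3-methylbut-2-ene
Product: 15 ethyl (2S,4S)-2-[(1R)-1-hydroxyethyl]-7-methyl-2-(3-methylbut-2-en-1-yl)-4-(prop-1-en-2-yl)oct-6-enoate, via dilithium alkoxide enolate 14 (not isolated)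
Conditions: LiN(iPr)2 (2.3 equiv), THF, −78 → −20 °C; then 5, DMPU, −78 → 0 °C; AcOH quench
Reagents that add atoms: none
Why: Fráter–Seebach alkylation: the lithium-chelated alkoxide enolate is prenylated anti to the carbinol methyl group, which sets the quaternary centre as (2S) whatever the C2 configuration of 13.

**Step 8**
Reactants: 15 ethyl (2S,4S)-2-[(1R)-1-hydroxyethyl]-7-methyl-2-(3-methylbut-2-en-1-yl)-4-(prop-1-en-2-yl)oct-6-enoate
Product: 16 ethyl (2S,4S)-2-acetyl-7-methyl-2-(3-methylbut-2-en-1-yl)-4-(prop-1-en-2-yl)oct-6-enoate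
Conditions: Dess–Martin periodinane, CH2Cl2, 0 °C → rt
Reagents that add atoms: none
Why: Dess–Martin oxidation of the secondary alcohol leaves a non-epimerisable quaternary centre whose ketone and ester arms are now chemically distinct.

**Step 9**
Reactants: 16 ethyl (2S,4S)-2-acetyl-7-methyl-2-(3-methylbut-2-en-1-yl)-4-(prop-1-en-2-yl)oct-6-enoate; 17 acetaldehyde
Product: 19 ethyl (2S,4S)-2-(3-hydroxybutanoyl)-7-methyl-2-(3-methylbut-2-en-1-yl)-4-(prop-1-en-2-yl)oct-6-enoate (carbinol epimers), via lithium enolate 18 (not isolated)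
Conditions: LiN(iPr)2 (1.1 equiv), THF, −78 °C; then 17 (3 equiv), −78 °C; AcOH quench at −78 °C
Reagents that add atoms: none
Why: Aldol addition of the only possible enolate (the methyl group) to acetaldehyde installs a masked acetyl group; the carbinol configuration is irrelevant, and the cold quench prevents lactonisation onto the ester.

**Step 10**
Reactants: 19 ethyl (2S,4S)-2-(3-hydroxybutanoyl)-7-methyl-2-(3-methylbut-2-en-1-yl)-4-(prop-1-en-2-yl)oct-6-enoate
Product: 20 ethyl (2S,4S)-2-{3-[(tert-butyldimethylsilyl)oxy]butanoyl}-7-methyl-2-(3-methylbut-2-en-1-yl)-4-(prop-1-en-2-yl)oct-6-enoate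
Conditions: TBSOTf, 2,6-lutidine, CH2Cl2, −78 → 0 °C
Reagents that add atoms: tert-butyldimethylsilyl trifluoromethanesulfonate, CC(C)(C)[Si](C)(C)OS(=O)(=O)C(F)(F)F
Why: Silylation of the secondary alcohol protects the masked acetyl group through the basic and oxidative steps that follow.

**Step 11**
Reactants: 21 (S)-4-benzyl-3-propionyloxazolidin-2-one; 17 acetaldehyde
Product: 23 (S)-4-benzyl-3-[(2S,3R)-3-hydroxy-2-methylbutanoyl]oxazolidin-2-one, via dibutylboron Z-enolate 22 (not isolated)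
Conditions: Bu2BOTf, iPr2NEt, CH2Cl2, 0 °C; then 17, −78 → 0 °C; then pH 7 buffer, MeOH, 30% H2O2, 0 °C
Reagents that add atoms: none
Why: Evans syn-aldol reaction: the Z-boron enolate reacts through a Zimmerman–Traxler chair under auxiliary control to give the (2S,3R) syn adduct, which holds both future pyranone stereocentres.

**Step 12**
Reactants: 23 (S)-4-benzyl-3-[(2S,3R)-3-hydroxy-2-methylbutanoyl]oxazolidin-2-one
Product: 24 (S)-4-benzyl-3-{(2S,3R)-2-methyl-3-[(triethylsilyl)oxy]butanoyl}oxazolidin-2-one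
Conditions: Et3SiCl, imidazole, DMF, 0 °C → rt
Reagents that add atoms: chlorotriethylsilane, CC[Si](Cl)(CC)CC
Why: Silylation as the acid-labile triethylsilyl ether allows its later removal in the presence of the TBS ether.

**Step 13**
Reactants: 24 (S)-4-benzyl-3-{(2S,3R)-2-methyl-3-[(triethylsilyl)oxy]butanoyl}oxazolidin-2-one
Product: 25 (2R,3R)-2-methyl-3-[(triethylsilyl)oxy]butan-1-ol
Conditions: LiBH4, MeOH (1.1 equiv), THF, 0 °C
Reagents that add atoms: none
Why: Reductive removal of the auxiliary with borohydride gives the primary alcohol without epimerising the α-centre (the descriptor changes only through CIP priorities).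

**Step 14**
Reactants: 25 (2R,3R)-2-methyl-3-[(triethylsilyl)oxy]butan-1-ol
Product: 26 (2S,3R)-2-methyl-3-[(triethylsilyl)oxy]butanal
Conditions: Dess–Martin periodinane, CH2Cl2, 0 °C → rt; used at once
Reagents that add atoms: none
Why: Dess–Martin oxidation gives the α-chiral aldehyde under non-basic conditions that do not epimerise it.

**Step 15**
Reactants: 20 ethyl (2S,4S)-2-{3-[(tert-butyldimethylsilyl)oxy]butanoyl}-7-methyl-2-(3-methylbut-2-en-1-yl)-4-(prop-1-en-2-yl)oct-6-enoate; 26 (2S,3R)-2-methyl-3-[(triethylsilyl)oxy]butanal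
Product: 28 ethyl (2S,4S)-2-[(4R,5R)-2-{1-[(tert-butyldimethylsilyl)oxy]ethyl}-3-hydroxy-4-methyl-5-[(triethylsilyl)oxy]hexanoyl]-7-methyl-2-(3-methylbut-2-en-1-yl)-4-(prop-1-en-2-yl)oct-6-enoate (diastereomer mixture at the unassigned carbons), via lithium enolate 27 (not isolated)
Conditions: LiN(iPr)2 (1.1 equiv), THF, −78 °C; then 26, −78 °C; AcOH quench at −78 °C
Reagents that add atoms: none
Why: Key intermolecular aldol addition: the enolate of 20 (enolisable only at the CH2 group) adds to aldehyde 26 and forms the C4–C4a bond that joins the two chiral fragments; the two new centres are removed in steps 16 and 17, so no selectivity is needed.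

**Step 16**
Reactants: 28 aldol adduct (name as in step 15)
Product: 29 ethyl (2S,4S)-2-[(4S,5R)-2-{1-[(tert-butyldimethylsilyl)oxy]ethyl}-4-methyl-3-oxo-5-[(triethylsilyl)oxy]hexanoyl]-7-methyl-2-(3-methylbut-2-en-1-yl)-4-(prop-1-en-2-yl)oct-6-enoate
Conditions: Dess–Martin periodinane, CH2Cl2, 0 °C → rt
Reagents that add atoms: none
Why: Dess–Martin oxidation gives the 1,3-diketone without base, so the silyloxy group β to the dicarbonyl unit is not eliminated.

**Step 17**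
Reactants: 29 silyl-protected 1,3-diketone (name as in step 16)
Product: 31 ethyl (2S,4S)-2-[(2R,3S)-5-{1-[(tert-butyldimethylsilyl)oxy]ethyl}-2,3-dimethyl-4-oxo-3,4-dihydro-2H-pyran-6-yl]-7-methyl-2-(3-methylbut-2-en-1-yl)-4-(prop-1-en-2-yl)oct-6-enoate, via hydroxy diketone 30 (not isolated)
Conditions: AcOH/THF/H2O 3:1:1, rt; then camphorsulfonic acid (10 mol %), CH2Cl2, 4 Å sieves, rt
Reagents that add atoms: none
Why: Acid removes the triethylsilyl ether and the freed hydroxyl condenses with the only ketone it can reach through a six-membered ring (cyclodehydration to the dihydropyranone, as in stegobinone syntheses), which places the ring oxygen on C8a and retains both methyl-bearing centres (cis, 2R,3S).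

**Step 18**
Reactants: 31 TBS-protected pyranone (name as in step 17)
Product: 32 ethyl (2S,4S)-2-[(2R,3S)-5-(1-hydroxyethyl)-2,3-dimethyl-4-oxo-3,4-dihydro-2H-pyran-6-yl]-7-methyl-2-(3-methylbut-2-en-1-yl)-4-(prop-1-en-2-yl)oct-6-enoate
Conditions: HF·pyridine, pyridine, THF, 0 °C → rt
Reagents that add atoms: none
Why: Fluoride desilylation under buffered acidic conditions frees the alcohol without the base that would epimerise the cis-dimethyl unit.

**Step 19**
Reactants: 32 hydroxyethyl pyranone (name as in step 18)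
Product: 33 ethyl (2S,4S)-2-[(2R,3S)-5-acetyl-2,3-dimethyl-4-oxo-3,4-dihydro-2H-pyran-6-yl]-7-methyl-2-(3-methylbut-2-en-1-yl)-4-(prop-1-en-2-yl)oct-6-enoate
Conditions: Dess–Martin periodinane, CH2Cl2, 0 °C → rt (run directly on crude 32)
Reagents that add atoms: none
Why: Dess–Martin oxidation of the allylic alcohol unmasks the acetyl group before the hydroxy ester can lactonise.

**Step 20**
Reactants: 33 acetyl pyranone ester (name as in step 19)
Product: 35 (2R,3S,8S)-5-hydroxy-2,3-dimethyl-8-(3-methylbut-2-en-1-yl)-8-[(2S)-5-methyl-2-(prop-1-en-2-yl)hex-4-en-1-yl]-2,3-dihydro-4H-chromene-4,7(8H)-dione, via lithium enolate 34 (not isolated)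
Conditions: LiN(SiMe3)2 (1.5 equiv), THF, −78 → 0 °C; then 1 M HCl
Reagents that add atoms: none
Why: Dieckmann-type intramolecular Claisen condensation: the kinetically formed acetyl enolate (least hindered, more acidic than the C3 methine) attacks the ester held cis across the ring alkene and closes ring A as a stabilised diketonate; the quaternary centre is not involved.

**Step 21**
Reactants: 35 bicyclic vinylogous acid (name as in step 20); 36 (E)-cinnamaldehyde
Product: 38 lactol of the Michael adduct [(S) benzylic centre; 2-hydroxy-4-phenyl-3,4-dihydro-2H-pyran ring closed on O5 and C6 of 35; anomer mixture], via open-chain aldehyde 37 (not isolated)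
Conditions: (S)-2-[diphenyl(trimethylsilyloxy)methyl]pyrrolidine (20 mol %), PhCO2H (20 mol %), CH2Cl2, 0 °C → rt
Reagents that add atoms: none
Why: Organocatalytic Michael addition through the iminium ion of cinnamaldehyde: the bulky group of the (S)-catalyst shields one face, so C6 adds to give the (S) benzylic centre (same facial sense as nitromethane and malonate additions), and the aldehyde then closes onto the enol oxygen.

**Step 22**
Reactants: 38 lactol (name as in step 21)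
Product: 39 enol δ-lactone [(4S)-4-phenyl-3,4-dihydro-2H-pyran-2-one ring closed on O5 and C6 of 35]
Conditions: Dess–Martin periodinane, CH2Cl2, 0 °C → rt
Reagents that add atoms: none
Why: Dess–Martin oxidation of the lactol to the lactone brings the side chain to the carboxylic acid oxidation level under neutral conditions.

**Step 23**
Reactants: 39 enol δ-lactone (name as in step 22)
Product: 40 (3S)-3-[(2R,3S,8S)-5-hydroxy-2,3-dimethyl-8-(3-methylbut-2-en-1-yl)-8-[(2S)-5-methyl-2-(prop-1-en-2-yl)hex-4-en-1-yl]-4,7-dioxo-3,4,7,8-tetrahydro-2H-chromen-6-yl]-3-phenylpropanoic acid (CNP0150579.2)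
Conditions: LiOH (2.2 equiv), THF/H2O 3:1, 0 °C, 30 min; then 1 M HCl to pH 3
Reagents that add atoms: lithium hydroxide, [Li+].[OH-]
Why: Saponification of the activated enol lactone (ester hydrolysis) frees the acid and the enol; the short cold treatment and the delocalised enolate protect the cis-dimethyl centre.

**Compound list**
1 | (R)-4-benzyloxazolidin-2-one | O=C1OC[C@@H](Cc2ccccc2)N1 | starting material
2 | 3-methylbut-2-enoyl chloride | CC(C)=CC(=O)Cl | starting material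
3 | lithium (R)-4-benzyl-2-oxooxazolidin-3-ide | [Li+].O=C1OC[C@@H](Cc2ccccc2)[N-]1 | intermediate
4 | (R)-4-benzyl-3-(3-methylbut-2-enoyl)oxazolidin-2-one | CC(C)=CC(=O)N1[C@H](Cc2ccccc2)COC1=O | intermediate
5 | 1-bromo-3-methylbut-2-ene | CC(C)=CCBr | starting material
6 | sodium Z-dienolate of 4 | [Na+].[O-]/C(=C\C(C)=C)N1[C@H](Cc2ccccc2)COC1=O | intermediate
7 | (R)-4-benzyl-3-[(2R)-5-methyl-2-(prop-1-en-2-yl)hex-4-enoyl]oxazolidin-2-one | C=C(C)[C@@H](CC=C(C)C)C(=O)N1[C@H](Cc2ccccc2)COC1=O | intermediate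
8 | (2R)-5-methyl-2-(prop-1-en-2-yl)hex-4-en-1-ol | C=C(C)[C@@H](CC=C(C)C)CO | intermediate
9 | (3R)-3-(iodomethyl)-2,6-dimethylhepta-1,5-diene | C=C(C)[C@@H](CC=C(C)C)CI | intermediate
10 | ethyl 3-oxobutanoate | CCOC(=O)CC(C)=O | starting material
11 | sodium enolate of 10 | [Na+].CCOC(=O)C=C(C)[O-] | intermediate
12 | ethyl (4S)-2-acetyl-7-methyl-4-(prop-1-en-2-yl)oct-6-enoate | C=C(C)[C@@H](CC=C(C)C)CC(C(C)=O)C(=O)OCC | intermediate
13 | ethyl (4S)-2-[(1R)-1-hydroxyethyl]-7-methyl-4-(prop-1-en-2-yl)oct-6-enoate | C=C(C)[C@@H](CC=C(C)C)CC([C@@H](C)O)C(=O)OCC | intermediate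
14 | dilithium alkoxide enolate of 13 | [Li+].[Li+].C=C(C)[C@@H](CC=C(C)C)CC(=C([O-])OCC)[C@@H](C)[O-] | intermediate
15 | ethyl (2S,4S)-2-[(1R)-1-hydroxyethyl]-7-methyl-2-(3-methylbut-2-en-1-yl)-4-(prop-1-en-2-yl)oct-6-enoate | C=C(C)[C@@H](CC=C(C)C)C[C@@](CC=C(C)C)([C@@H](C)O)C(=O)OCC | intermediate
16 | ethyl (2S,4S)-2-acetyl-7-methyl-2-(3-methylbut-2-en-1-yl)-4-(prop-1-en-2-yl)oct-6-enoate | C=C(C)[C@@H](CC=C(C)C)C[C@@](CC=C(C)C)(C(C)=O)C(=O)OCC | intermediate
17 | acetaldehyde | CC=O | starting material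
18 | lithium enolate of 16 | [Li+].C=C(C)[C@@H](CC=C(C)C)C[C@@](CC=C(C)C)(C(=C)[O-])C(=O)OCC | intermediate
19 | ethyl (2S,4S)-2-(3-hydroxybutanoyl)-7-methyl-2-(3-methylbut-2-en-1-yl)-4-(prop-1-en-2-yl)oct-6-enoate | C=C(C)[C@@H](CC=C(C)C)C[C@@](CC=C(C)C)(C(=O)CC(C)O)C(=O)OCC | intermediate
20 | ethyl (2S,4S)-2-{3-[(tert-butyldimethylsilyl)oxy]butanoyl}-7-methyl-2-(3-methylbut-2-en-1-yl)-4-(prop-1-en-2-yl)oct-6-enoate | C=C(C)[C@@H](CC=C(C)C)C[C@@](CC=C(C)C)(C(=O)CC(C)O[Si](C)(C)C(C)(C)C)C(=O)OCC | intermediate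
21 | (S)-4-benzyl-3-propionyloxazolidin-2-one | CCC(=O)N1[C@@H](Cc2ccccc2)COC1=O | starting material
22 | dibutylboron Z-enolate of 21 | CCCCB(CCCC)O/C(=C\C)N1[C@@H](Cc2ccccc2)COC1=O | intermediate
23 | (S)-4-benzyl-3-[(2S,3R)-3-hydroxy-2-methylbutanoyl]oxazolidin-2-one | C[C@@H](O)[C@H](C)C(=O)N1[C@@H](Cc2ccccc2)COC1=O | intermediate
24 | (S)-4-benzyl-3-{(2S,3R)-2-methyl-3-[(triethylsilyl)oxy]butanoyl}oxazolidin-2-one | CC[Si](CC)(CC)O[C@H](C)[C@H](C)C(=O)N1[C@@H](Cc2ccccc2)COC1=O | intermediate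
25 | (2R,3R)-2-methyl-3-[(triethylsilyl)oxy]butan-1-ol | CC[Si](CC)(CC)O[C@H](C)[C@H](C)CO | intermediate
26 | (2S,3R)-2-methyl-3-[(triethylsilyl)oxy]butanal | CC[Si](CC)(CC)O[C@H](C)[C@H](C)C=O | intermediate
27 | lithium enolate of 20 | [Li+].C=C(C)[C@@H](CC=C(C)C)C[C@@](CC=C(C)C)(C([O-])=CC(C)O[Si](C)(C)C(C)(C)C)C(=O)OCC | intermediate
28 | aldol adduct of 20 and 26 (name in step 15) | C=C(C)[C@@H](CC=C(C)C)C[C@@](CC=C(C)C)(C(=O)C(C(C)O[Si](C)(C)C(C)(C)C)C(O)[C@@H](C)[C@@H](C)O[Si](CC)(CC)CC)C(=O)OCC | intermediate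
29 | silyl-protected 1,3-diketone (name in step 16) | C=C(C)[C@@H](CC=C(C)C)C[C@@](CC=C(C)C)(C(=O)C(C(C)O[Si](C)(C)C(C)(C)C)C(=O)[C@@H](C)[C@@H](C)O[Si](CC)(CC)CC)C(=O)OCC | intermediate
30 | ethyl (2S,4S)-2-[(4S,5R)-2-{1-[(tert-butyldimethylsilyl)oxy]ethyl}-5-hydroxy-4-methyl-3-oxohexanoyl]-7-methyl-2-(3-methylbut-2-en-1-yl)-4-(prop-1-en-2-yl)oct-6-enoate | C=C(C)[C@@H](CC=C(C)C)C[C@@](CC=C(C)C)(C(=O)C(C(C)O[Si](C)(C)C(C)(C)C)C(=O)[C@@H](C)[C@@H](C)O)C(=O)OCC | intermediate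
31 | TBS-protected pyranone (name in step 17) | C=C(C)[C@@H](CC=C(C)C)C[C@@](CC=C(C)C)(C1=C(C(C)O[Si](C)(C)C(C)(C)C)C(=O)[C@@H](C)[C@@H](C)O1)C(=O)OCC | intermediate
32 | hydroxyethyl pyranone (name in step 18) | C=C(C)[C@@H](CC=C(C)C)C[C@@](CC=C(C)C)(C1=C(C(C)O)C(=O)[C@@H](C)[C@@H](C)O1)C(=O)OCC | intermediate
33 | acetyl pyranone ester (name in step 19) | C=C(C)[C@@H](CC=C(C)C)C[C@@](CC=C(C)C)(C1=C(C(C)=O)C(=O)[C@@H](C)[C@@H](C)O1)C(=O)OCC | intermediate
34 | lithium enolate of 33 | [Li+].C=C(C)[C@@H](CC=C(C)C)C[C@@](CC=C(C)C)(C1=C(C(=C)[O-])C(=O)[C@@H](C)[C@@H](C)O1)C(=O)OCC | intermediate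
35 | (2R,3S,8S)-5-hydroxy-2,3-dimethyl-8-(3-methylbut-2-en-1-yl)-8-[(2S)-5-methyl-2-(prop-1-en-2-yl)hex-4-en-1-yl]-2,3-dihydro-4H-chromene-4,7(8H)-dione | C=C(C)[C@@H](CC=C(C)C)C[C@]1(CC=C(C)C)C(=O)C=C(O)C2=C1O[C@H](C)[C@H](C)C2=O | intermediate
36 | (E)-cinnamaldehyde | O=C/C=C/c1ccccc1 | starting material
37 | (3S)-3-(chromenyl)-3-phenylpropanal, the open Michael adduct of 35 | C=C(C)[C@@H](CC=C(C)C)C[C@]1(CC=C(C)C)C(=O)C([C@@H](CC=O)c2ccccc2)=C(O)C2=C1O[C@H](C)[C@H](C)C2=O | intermediate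
38 | lactol of 37 closed on O5 (anomer mixture) | C=C(C)[C@@H](CC=C(C)C)C[C@]1(CC=C(C)C)C(=O)C3=C(OC(O)C[C@H]3c4ccccc4)C2=C1O[C@H](C)[C@H](C)C2=O | intermediate
39 | enol δ-lactone closed on O5 | C=C(C)[C@@H](CC=C(C)C)C[C@]1(CC=C(C)C)C(=O)C3=C(OC(=O)C[C@H]3c4ccccc4)C2=C1O[C@H](C)[C@H](C)C2=O | intermediate
40 | (3S)-3-[(2R,3S,8S)-5-hydroxy-2,3-dimethyl-8-(3-methylbut-2-en-1-yl)-8-[(2S)-5-methyl-2-(prop-1-en-2-yl)hex-4-en-1-yl]-4,7-dioxo-3,4,7,8-tetrahydro-2H-chromen-6-yl]-3-phenylpropanoic acid | C=C(C)[C@@H](CC=C(C)C)C[C@]1(CC=C(C)C)C(=O)C([C@@H](CC(=O)O)c2ccccc2)=C(O)C2=C1O[C@H](C)[C@H](C)C2=O | target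

**Totals**
Total step count: 23. Longest linear sequence: 19 steps (steps 1–10 and 15–23, from 1 to 40); the aldehyde branch (steps 11–14) joins at step 15.

**Three steps most likely to fail**

Step 6. The hydrogenation must reduce a hindered, α-branched β-keto ester with high facial control while leaving three alkenes, one of them next to a stereocentre, untouched. The fallback sets the carbinol by an Evans syn-aldol instead of a reduction; it sets out from iodide 9 and comes back at 13. Diethyl malonate is alkylated with 9 (NaH, THF/DMF, 60 °C) to give diethyl 2-[(2S)-5-methyl-2-(prop-1-en-2-yl)hex-4-en-1-yl]propanedioate F1. Saponification (KOH, EtOH/H2O) gives 2-[(2S)-5-methyl-2-(prop-1-en-2-yl)hex-4-en-1-yl]propanedioic acid F2, and heating to 140 °C gives (4R)-7-methyl-4-(prop-1-en-2-yl)oct-6-enoic acid F3. Coupling to (S)-4-benzyloxazolidin-2-one (the auxiliary recovered in step 13; pivaloyl chloride, Et3N, LiCl, THF) gives (S)-4-benzyl-3-[(4R)-7-methyl-4-(prop-1-en-2-yl)oct-6-enoyl]oxazolidin-2-one F4. Bu2BOTf/iPr2NEt and acetaldehyde 17 then give the syn aldol (S)-4-benzyl-3-{(2S,4S)-2-[(1R)-1-hydroxyethyl]-7-methyl-4-(prop-1-en-2-yl)oct-6-enoyl}oxazolidin-2-one F5. LiOH/H2O2 gives (2S,4S)-2-[(1R)-1-hydroxyethyl]-7-methyl-4-(prop-1-en-2-yl)oct-6-enoic acid F6, and EtI/K2CO3 in DMF gives 13 as its single (2S) epimer, which enters step 7 unchanged.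

Step 15. The enolate of 20 is flanked by a quaternary carbon and a silyloxyethyl group, so the aldol may be slow or lose silanolate, and the later cyclodehydration (step 17) is correspondingly crowded. The fallback reverses the order of C4a substitution; it sets out from ketone 16 (with aldehyde 26) and comes back at 33. The unhindered methyl-ketone enolate of 16 (LiN(iPr)2, THF, −78 °C) adds to 26 to give ethyl (2S,4S)-2-{(4R,5R)-3-hydroxy-4-methyl-5-[(triethylsilyl)oxy]hexanoyl}-7-methyl-2-(3-methylbut-2-en-1-yl)-4-(prop-1-en-2-yl)oct-6-enoate F7. Dess–Martin oxidation gives ethyl (2S,4S)-7-methyl-2-{(4S,5R)-4-methyl-3-oxo-5-[(triethylsilyl)oxy]hexanoyl}-2-(3-methylbut-2-en-1-yl)-4-(prop-1-en-2-yl)oct-6-enoate F8. AcOH/THF/H2O frees ethyl (2S,4S)-2-[(4S,5R)-5-hydroxy-4-methyl-3-oxohexanoyl]-7-methyl-2-(3-methylbut-2-en-1-yl)-4-(prop-1-en-2-yl)oct-6-enoate F9, which camphorsulfonic acid closes to ethyl (2S,4S)-2-[(2R,3S)-2,3-dimethyl-4-oxo-3,4-dihydro-2H-pyran-6-yl]-7-methyl-2-(3-methylbut-2-en-1-yl)-4-(prop-1-en-2-yl)oct-6-enoate F10. α-Iodination (iodine, pyridine, CH2Cl2) gives ethyl (2S,4S)-2-[(2R,3S)-5-iodo-2,3-dimethyl-4-oxo-3,4-dihydro-2H-pyran-6-yl]-7-methyl-2-(3-methylbut-2-en-1-yl)-4-(prop-1-en-2-yl)oct-6-enoate F11. Stille coupling with tributyl(1-ethoxyvinyl)stannane (Pd(PPh3)4, toluene, 90 °C) gives ethyl (2S,4S)-2-[(2R,3S)-5-(1-ethoxyvinyl)-2,3-dimethyl-4-oxo-3,4-dihydro-2H-pyran-6-yl]-7-methyl-2-(3-methylbut-2-en-1-yl)-4-(prop-1-en-2-yl)oct-6-enoate F12, and 1 M HCl in THF at 0 °C hydrolyses the enol ether to 33. The weak point of this fallback is the iodination next to three alkenes.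

Step 21. Catalyst control on a hindered, chiral, acidic nucleophile is unproven; the addition may be slow or give a poor diastereomer ratio. The fallback uses a Knoevenagel–Michael–lactonisation sequence with Meldrum's acid and accepts separation of epimers; it sets out from 35 and comes back at 39. Benzaldehyde and Meldrum's acid (piperidine/AcOH cat.) give 5-benzylidene-2,2-dimethyl-1,3-dioxane-4,6-dione F13. With 35 (Et3N 10 mol %, MeCN, 70 °C) Michael addition gives 5-[(chromen-6-yl)(phenyl)methyl]-2,2-dimethyl-1,3-dioxane-4,6-dione F14, which lactonises onto the C5 enol with loss of acetone and carbon dioxide. No facial control is expected, so 39 is formed together with its (4R)-phenyl epimer F15 (about 1:1); they are separated by preparative HPLC and 39 goes on to step 23.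

**Further compounds**
F1 | step 6 | diethyl 2-[(2S)-5-methyl-2-(prop-1-en-2-yl)hex-4-en-1-yl]propanedioate | C=C(C)[C@@H](CC=C(C)C)CC(C(=O)OCC)C(=O)OCC
F2 | step 6 | 2-[(2S)-5-methyl-2-(prop-1-en-2-yl)hex-4-en-1-yl]propanedioic acid | C=C(C)[C@@H](CC=C(C)C)CC(C(=O)O)C(=O)O
F3 | step 6 | (4R)-7-methyl-4-(prop-1-en-2-yl)oct-6-enoic acid | C=C(C)[C@@H](CC=C(C)C)CCC(=O)O
F4 | step 6 | (S)-4-benzyl-3-[(4R)-7-methyl-4-(prop-1-en-2-yl)oct-6-enoyl]oxazolidin-2-one | C=C(C)[C@@H](CC=C(C)C)CCC(=O)N1[C@@H](Cc2ccccc2)COC1=O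
F5 | step 6 | (S)-4-benzyl-3-{(2S,4S)-2-[(1R)-1-hydroxyethyl]-7-methyl-4-(prop-1-en-2-yl)oct-6-enoyl}oxazolidin-2-one | C=C(C)[C@@H](CC=C(C)C)C[C@@H]([C@@H](C)O)C(=O)N1[C@@H](Cc2ccccc2)COC1=O
F6 | step 6 | (2S,4S)-2-[(1R)-1-hydroxyethyl]-7-methyl-4-(prop-1-en-2-yl)oct-6-enoic acid | C=C(C)[C@@H](CC=C(C)C)C[C@@H]([C@@H](C)O)C(=O)O
F7 | step 15 | ethyl (2S,4S)-2-{(4R,5R)-3-hydroxy-4-methyl-5-[(triethylsilyl)oxy]hexanoyl}-7-methyl-2-(3-methylbut-2-en-1-yl)-4-(prop-1-en-2-yl)oct-6-enoate | C=C(C)[C@@H](CC=C(C)C)C[C@@](CC=C(C)C)(C(=O)CC(O)[C@@H](C)[C@@H](C)O[Si](CC)(CC)CC)C(=O)OCC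
F8 | step 15 | ethyl (2S,4S)-7-methyl-2-{(4S,5R)-4-methyl-3-oxo-5-[(triethylsilyl)oxy]hexanoyl}-2-(3-methylbut-2-en-1-yl)-4-(prop-1-en-2-yl)oct-6-enoate | C=C(C)[C@@H](CC=C(C)C)C[C@@](CC=C(C)C)(C(=O)CC(=O)[C@@H](C)[C@@H](C)O[Si](CC)(CC)CC)C(=O)OCC
F9 | step 15 | ethyl (2S,4S)-2-[(4S,5R)-5-hydroxy-4-methyl-3-oxohexanoyl]-7-methyl-2-(3-methylbut-2-en-1-yl)-4-(prop-1-en-2-yl)oct-6-enoate | C=C(C)[C@@H](CC=C(C)C)C[C@@](CC=C(C)C)(C(=O)CC(=O)[C@@H](C)[C@@H](C)O)C(=O)OCC
F10 | step 15 | ethyl (2S,4S)-2-[(2R,3S)-2,3-dimethyl-4-oxo-3,4-dihydro-2H-pyran-6-yl]-7-methyl-2-(3-methylbut-2-en-1-yl)-4-(prop-1-en-2-yl)oct-6-enoate | C=C(C)[C@@H](CC=C(C)C)C[C@@](CC=C(C)C)(C1=CC(=O)[C@@H](C)[C@@H](C)O1)C(=O)OCC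
F11 | step 15 | ethyl (2S,4S)-2-[(2R,3S)-5-iodo-2,3-dimethyl-4-oxo-3,4-dihydro-2H-pyran-6-yl]-7-methyl-2-(3-methylbut-2-en-1-yl)-4-(prop-1-en-2-yl)oct-6-enoate | C=C(C)[C@@H](CC=C(C)C)C[C@@](CC=C(C)C)(C1=C(I)C(=O)[C@@H](C)[C@@H](C)O1)C(=O)OCC
F12 | step 15 | ethyl (2S,4S)-2-[(2R,3S)-5-(1-ethoxyvinyl)-2,3-dimethyl-4-oxo-3,4-dihydro-2H-pyran-6-yl]-7-methyl-2-(3-methylbut-2-en-1-yl)-4-(prop-1-en-2-yl)oct-6-enoate | C=C(C)[C@@H](CC=C(C)C)C[C@@](CC=C(C)C)(C1=C(C(=C)OCC)C(=O)[C@@H](C)[C@@H](C)O1)C(=O)OCC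
F13 | step 21 | 5-benzylidene-2,2-dimethyl-1,3-dioxane-4,6-dione | CC1(C)OC(=O)C(=Cc2ccccc2)C(=O)O1
F14 | step 21 | 5-[(chromen-6-yl)(phenyl)methyl]-2,2-dimethyl-1,3-dioxane-4,6-dione from 35 (benzylic epimers) | C=C(C)[C@@H](CC=C(C)C)C[C@]1(CC=C(C)C)C(=O)C(C(c2ccccc2)C2C(=O)OC(C)(C)OC2=O)=C(O)C2=C1O[C@H](C)[C@H](C)C2=O
F15 | step 21 | (4R)-phenyl epimer of enol δ-lactone 39 | C=C(C)[C@@H](CC=C(C)C)C[C@]1(CC=C(C)C)C(=O)C3=C(OC(=O)C[C@@H]3c4ccccc4)C2=C1O[C@H](C)[C@H](C)C2=O
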